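**Strategy.** The upper flavan is cut at C4–C4a and O1–C2. Ring A is a free phloroglucinol nucleus whose three ring carbons and three oxygens are equivalent, and C4 stands 1,3 to C2 in ring C. Ring C is therefore one arene carbon and one phenolic oxygen of phloroglucinol bridging Cβ and the carbonyl carbon of a chalcone. That chalcone bears C8 of ring D of perbenzylated (+)-catechin on Cβ and ring B on the ketone. One catalytic asymmetric Friedel–Crafts conjugate addition with cyclodehydration forms both bonds, closes ring C as a flav-2-ene and sets C4. A single hydrogenation then sets C2 and removes all seven benzyl groups.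

Key step: step 7

Remarks on the chemistry:
- Upper unit: rings A, C (pyran), B. Lower catechin unit: rings D, F (pyran), E. "Penta-O-benzylcatechin-8-yl" means (2R,3S)-3,5,7-tris(benzyloxy)-2-[3,4-bis(benzyloxy)phenyl]chroman-8-yl.
- The C3 hydroxyl of ring F is carried as a benzyl ether, not a silyl ether. One hydrogenation then removes every protecting group, and the free polyphenol never meets fluoride or base.
- The catalyst in step 7 is the squaramide 3-[3,5-bis(trifluoromethyl)anilino]-4-[(9-deoxy-epi-quinin-9-yl)amino]cyclobut-3-ene-1,2-dione or its quinidine-derived pseudo-enantiomer, whichever delivers the drawn configuration at C4. The sense of induction is to be confirmed after step 8 by NOE between H-2 and H-4 and by comparison with the C4 epimer.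
- In step 8 alkene saturation and the seven hydrogenolyses run side by side in no fixed order, so no single intermediate is defined there.

**Step 1**
Reactants: 1 (+)-catechin
Product: 2 5,7,3',4'-tetra-O-benzyl-(+)-catechin
Conditions: BnBr (4.4 equiv), K2CO3, DMF, 0 °C to rt, argon
Reagents that add atoms: benzyl bromide, BrCc1ccccc1
Why: Williamson etherification in which carbonate deprotonates only the four phenols, so the secondary C3 alcohol stays free and the mild, cold conditions limit C-benzylation and C2 epimerisation.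

**Step 2**
Reactants: 2 5,7,3',4'-tetra-O-benzyl-(+)-catechin
Product: 3 8-bromo-5,7,3',4'-tetra-O-benzyl-(+)-catechin
Conditions: NBS (1.0 equiv), CH2Cl2, −78 °C to rt, dark
Reagents that add atoms: N-bromosuccinimide, O=C1CCC(=O)N1Br
Why: Electrophilic aromatic bromination of the trioxygenated ring D, for which C8 is the established site of attack in tetra-O-benzyl flavan-3-ols.

**Step 3**
Reactants: 3 8-bromo-5,7,3',4'-tetra-O-benzyl-(+)-catechin
Product: 4 8-bromo-3,5,7,3',4'-penta-O-benzyl-(+)-catechin
Conditions: NaH, BnBr, TBAI (cat.), THF, 0 °C to rt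
Reagents that add atoms: benzyl bromide, BrCc1ccccc1
Why: Williamson etherification of the secondary alkoxide; no stereocentre is touched because C2 cannot open to a quinone methide once the ring E phenols are capped.

**Step 4**
Reactants: 4 8-bromo-3,5,7,3',4'-penta-O-benzyl-(+)-catechin
Product: 6 3,5,7,3',4'-penta-O-benzyl-(+)-catechin-8-carbaldehyde, via 8-lithio arene 5 (not isolated)
Conditions: n-BuLi (1.05 equiv), THF, −78 °C; DMF, −78 to 0 °C; H2O
Reagents that add atoms: N,N-dimethylformamide, CN(C)C=O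
Why: Bromine–lithium exchange at −78 °C outruns any attack on the benzyl ethers, and aryllithium 5 is formylated by DMF (Bouveault aldehyde synthesis), the aldehyde being released on aqueous quench.

**Step 5**
Reactants: 7 3',4'-dihydroxyacetophenone
Product: 8 3',4'-bis(benzyloxy)acetophenone
Conditions: BnBr (2.2 equiv), K2CO3, DMF, 60 °C
Reagents that add atoms: benzyl bromide, BrCc1ccccc1
Why: Williamson etherification of both catechol hydroxyls, a routine protection of this ketone.

**Step 6**
Reactants: 6 3,5,7,3',4'-penta-O-benzyl-(+)-catechin-8-carbaldehyde; 8 3',4'-bis(benzyloxy)acetophenone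
Product: 10 (E)-1-[3,4-bis(benzyloxy)phenyl]-3-(penta-O-benzylcatechin-8-yl)prop-2-en-1-one, via aldol adduct 9 (not isolated)
Conditions: KOH, EtOH/THF, rt to 40 °C
Reagents that add atoms: none
Why: Claisen–Schmidt condensation in which the enolate of 8 adds to the non-enolisable aldehyde and E1cB loss of water from 9 gives the thermodynamic E-enone, as known for 2,4,6-trialkoxybenzaldehydes; the benzyl ethers and the ring F stereocentres are inert to hydroxide.

**Step 7**
Reactants: 10 (E)-1-[3,4-bis(benzyloxy)phenyl]-3-(penta-O-benzylcatechin-8-yl)prop-2-en-1-one; 11 phloroglucinol (anhydrous)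
Product: 14 (4S)-2-[3,4-bis(benzyloxy)phenyl]-4-(penta-O-benzylcatechin-8-yl)-4H-chromene-5,7-diol, via open Friedel–Crafts adduct 12 (not isolated), via cyclic hemiketal 13 (not isolated)
Conditions: 11 (4 equiv), quinine- or quinidine-derived squaramide (10 mol %, the pseudo-enantiomer that delivers 4S), CH2Cl2/THF 4:1, −20 °C; then PPTS (30 mol %), 4 Å MS, rt, same flask
Reagents that add atoms: none
Why: The quinuclidine nitrogen of the chosen catalyst hydrogen-bonds and partly deprotonates one hydroxyl of 11 while the two squaramide N–H bonds hold the enone carbonyl, so a ring carbon of 11 adds to the Re face of Cβ of 10 and, after rearomatisation, C4–C4a of adduct 12 is in place. The closest known reaction type is the organocatalytic asymmetric Friedel–Crafts conjugate addition and cyclodehydration of naphthols, sesamol and cyclic 1,3-diones with enones under bifunctional hydrogen-bond catalysis, which gives 4-aryl-4H-chromenes. Ring C closes by 6-exo-trig attack of the ortho phenolic oxygen on the ketone (O1–C2, hemiketal 13), and PPTS with molecular sieves then removes water to leave the C2=C3 enol ether conjugated with ring B. The new stereocentre C4 is set in the carbon–carbon bond-forming event under catalyst control. Regiochemistry needs no control, because every ring carbon and every hydroxyl of 11 is equivalent and Cβ already carries C8 of ring D. Mono-alkylation should be secured by the fourfold excess of 11, and the near-neutral medium avoids acid-induced loss of an aryl group from C4.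

**Step 8**
Reactants: 14 (4S)-2-[3,4-bis(benzyloxy)phenyl]-4-(penta-O-benzylcatechin-8-yl)-4H-chromene-5,7-diol
Product: 15 (2S,4S)-2-(3,4-dihydroxyphenyl)-4-[(2R,3S)-2-(3,4-dihydroxyphenyl)-3,5,7-trihydroxychroman-8-yl]chromane-5,7-diol (CNP0180676.1)
Conditions: H2 (1 atm), Pd(OH)2/C, THF/MeOH 1:1, rt
Reagents that add atoms: none
Why: Heterogeneous hydrogenation should deliver H2 to the C2=C3 enol ether from the face opposite the pseudo-axial C4 aryl group, which sets C2 as S with H-2 and H-4 cis (as known for 2,4-diaryl-4H-chromenes), while hydrogenolysis of all seven benzyl ethers runs in the same operation and the benzylic O1–C2 bonds survive as in standard debenzylations of catechin derivatives.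

**Compound list**
1 | (+)-catechin, (2R,3S)-2-(3,4-dihydroxyphenyl)chromane-3,5,7-triol | Oc1cc(O)c2c(c1)O[C@H](c1ccc(O)c(O)c1)[C@@H](O)C2 | starting material
2 | 5,7,3',4'-tetra-O-benzyl-(+)-catechin | O(Cc3ccccc3)c1cc(OCc3ccccc3)c2c(c1)O[C@H](c4ccc(OCc3ccccc3)c(OCc3ccccc3)c4)[C@@H](O)C2 | intermediate
3 | 8-bromo-5,7,3',4'-tetra-O-benzyl-(+)-catechin | Brc1c(OCc3ccccc3)cc(OCc3ccccc3)c2c1O[C@H](c4ccc(OCc3ccccc3)c(OCc3ccccc3)c4)[C@@H](O)C2 | intermediate
4 | 8-bromo-3,5,7,3',4'-penta-O-benzyl-(+)-catechin | Brc1c(OCc3ccccc3)cc(OCc3ccccc3)c2c1O[C@H](c4ccc(OCc3ccccc3)c(OCc3ccccc3)c4)[C@@H](OCc3ccccc3)C2 | intermediate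
5 | 8-lithio-3,5,7,3',4'-penta-O-benzyl-(+)-catechin | [Li]c1c(OCc3ccccc3)cc(OCc3ccccc3)c2c1O[C@H](c4ccc(OCc3ccccc3)c(OCc3ccccc3)c4)[C@@H](OCc3ccccc3)C2 | intermediate (not isolated)
6 | 3,5,7,3',4'-penta-O-benzyl-(+)-catechin-8-carbaldehyde | O=Cc1c(OCc3ccccc3)cc(OCc3ccccc3)c2c1O[C@H](c4ccc(OCc3ccccc3)c(OCc3ccccc3)c4)[C@@H](OCc3ccccc3)C2 | intermediate
7 | 3',4'-dihydroxyacetophenone | CC(=O)c1ccc(O)c(O)c1 | starting material
8 | 3',4'-bis(benzyloxy)acetophenone | CC(=O)c1ccc(OCc3ccccc3)c(OCc3ccccc3)c1 | intermediate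
9 | 1-[3,4-bis(benzyloxy)phenyl]-3-hydroxy-3-(penta-O-benzylcatechin-8-yl)propan-1-one (carbinol epimers) | O=C(c1ccc(OCc3ccccc3)c(OCc3ccccc3)c1)CC(O)c1c(OCc3ccccc3)cc(OCc3ccccc3)c2c1O[C@H](c4ccc(OCc3ccccc3)c(OCc3ccccc3)c4)[C@@H](OCc3ccccc3)C2 | intermediate (not isolated)
10 | (E)-1-[3,4-bis(benzyloxy)phenyl]-3-(penta-O-benzylcatechin-8-yl)prop-2-en-1-one | O=C(c1ccc(OCc3ccccc3)c(OCc3ccccc3)c1)/C=C/c1c(OCc3ccccc3)cc(OCc3ccccc3)c2c1O[C@H](c4ccc(OCc3ccccc3)c(OCc3ccccc3)c4)[C@@H](OCc3ccccc3)C2 | intermediate
11 | phloroglucinol, benzene-1,3,5-triol | Oc1cc(O)cc(O)c1 | starting material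
12 | (3S)-1-[3,4-bis(benzyloxy)phenyl]-3-(penta-O-benzylcatechin-8-yl)-3-(2,4,6-trihydroxyphenyl)propan-1-one | O=C(c1ccc(OCc3ccccc3)c(OCc3ccccc3)c1)C[C@@H](c1c(O)cc(O)cc1O)c1c(OCc3ccccc3)cc(OCc3ccccc3)c2c1O[C@H](c4ccc(OCc3ccccc3)c(OCc3ccccc3)c4)[C@@H](OCc3ccccc3)C2 | intermediate (not isolated)
13 | (4S)-2-[3,4-bis(benzyloxy)phenyl]-4-(penta-O-benzylcatechin-8-yl)chromane-2,5,7-triol (C2 epimers) | Oc1cc(O)c2c(c1)OC(O)(c1ccc(OCc3ccccc3)c(OCc3ccccc3)c1)C[C@@H]2c1c(OCc3ccccc3)cc(OCc3ccccc3)c2c1O[C@H](c4ccc(OCc3ccccc3)c(OCc3ccccc3)c4)[C@@H](OCc3ccccc3)C2 | intermediate (not isolated)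
14 | (4S)-2-[3,4-bis(benzyloxy)phenyl]-4-(penta-O-benzylcatechin-8-yl)-4H-chromene-5,7-diol | Oc1cc(O)c2c(c1)OC(c1ccc(OCc3ccccc3)c(OCc3ccccc3)c1)=C[C@@H]2c1c(OCc3ccccc3)cc(OCc3ccccc3)c2c1O[C@H](c4ccc(OCc3ccccc3)c(OCc3ccccc3)c4)[C@@H](OCc3ccccc3)C2 | intermediate
15 | (2S,4S)-2-(3,4-dihydroxyphenyl)-4-[(2R,3S)-2-(3,4-dihydroxyphenyl)-3,5,7-trihydroxychroman-8-yl]chromane-5,7-diol | Oc1cc(O)c2c(c1)O[C@H](c1ccc(O)c(O)c1)C[C@@H]2c1c(O)cc(O)c2c1O[C@H](c1ccc(O)c(O)c1)[C@@H](O)C2 | target

**Totals.** Total step count: 8. Longest linear sequence: 7 steps (steps 1, 2, 3, 4, 6, 7, 8); step 5 is a one-step side branch.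

**Steps most likely to fail**

1. Step 7. The β-carbon is flanked by two ortho oxygens and is electron-rich, so conversion may be slow. Facial control by the catalyst may be weak against the chiral substrate. The resorcinol-type ring A of the product may be alkylated a second time, and acid may expel an aryl group from C4. Fallback, setting out from 2 and returning at 15: the other bond to C4 is formed instead. C8 of 2 is added to C4 of purchased luteolinidin chloride ([Cl-].Oc1cc(O)c2ccc(-c3ccc(O)c(O)c3)[o+]c2c1) in MeOH/THF with a little AcOH at rt. This is the classical addition of a phloroglucinol-type arene to a flavylium salt, and the 7-O-benzyl group of 2 blocks any later ketalisation onto C2. It should give (4S)-2-(3,4-dihydroxyphenyl)-4-(5,7,3',4'-tetra-O-benzylcatechin-8-yl)-4H-chromene-5,7-diol F1 together with its C4 epimer, since C4 is then under substrate control only. The epimers are separated by chromatography, and hydrogenation of F1 under the conditions of step 8 gives 15.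

2. Step 8. The double bond may migrate from C2=C3 toward C4 on the palladium surface, which would erase the C4 configuration. The facial bias at C2 may be insufficient, and the benzylic O1–C2 bond may be opened by hydrogenolysis. Fallback, setting out from 14 and returning at 15: ionic hydrogenation with Et3SiH and TFA in CH2Cl2 at −40 °C. Protonation at C3 gives the 2-aryl oxocarbenium ion and hydride is delivered to C2 anti to the C4 aryl group, so C4 is never touched. This should give (2S,4S)-2-[3,4-bis(benzyloxy)phenyl]-4-(penta-O-benzylcatechin-8-yl)chromane-5,7-diol F2. Hydrogenolysis of F2 (H2, Pd(OH)2/C, THF/MeOH), now without an alkene present, gives 15.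

3. Step 4. The hindered aryllithium may be protonated before it meets DMF (net loss of bromine), or the organolithium may attack benzylic positions of the ethers. Fallback, setting out from 4 and returning at 6: the carbon is introduced by cross-coupling. Suzuki–Miyaura vinylation of 4 with vinylboronic acid pinacol ester (Pd(OAc)2, SPhos, K3PO4, toluene/H2O, 80 °C) should give 8-vinyl-3,5,7,3',4'-penta-O-benzyl-(+)-catechin F3. Lemieux–Johnson cleavage of F3 (OsO4 cat., NaIO4, 2,6-lutidine, dioxane/H2O, rt) gives 6.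

**Further compounds**
F1 | step 7 | (4S)-2-(3,4-dihydroxyphenyl)-4-(5,7,3',4'-tetra-O-benzylcatechin-8-yl)-4H-chromene-5,7-diol | Oc1cc(O)c2c(c1)OC(c1ccc(O)c(O)c1)=C[C@@H]2c1c(OCc3ccccc3)cc(OCc3ccccc3)c2c1O[C@H](c4ccc(OCc3ccccc3)c(OCc3ccccc3)c4)[C@@H](O)C2
F2 | step 8 | (2S,4S)-2-[3,4-bis(benzyloxy)phenyl]-4-(penta-O-benzylcatechin-8-yl)chromane-5,7-diol | Oc1cc(O)c2c(c1)O[C@H](c1ccc(OCc3ccccc3)c(OCc3ccccc3)c1)C[C@@H]2c1c(OCc3ccccc3)cc(OCc3ccccc3)c2c1O[C@H](c4ccc(OCc3ccccc3)c(OCc3ccccc3)c4)[C@@H](OCc3ccccc3)C2
F3 | step 4 | 8-vinyl-3,5,7,3',4'-penta-O-benzyl-(+)-catechin | C=Cc1c(OCc3ccccc3)cc(OCc3ccccc3)c2c1O[C@H](c4ccc(OCc3ccccc3)c(OCc3ccccc3)c4)[C@@H](OCc3ccccc3)C2
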